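The route rests on disconnecting the ketone carbon from C6 of the pyrrole ring. In the key step a chloroiminium ion, made from a 4-benzyloxybenzoic morpholide and POCl3, attacks the C6–H bond of the 5-aryl-7-deazaxanthine 7; hydrolysis then delivers the diaryl ketone, so the complete rigidin skeleton is assembled in one operation without prior functionalisation of the heterocycle. The step exploits C6 as the only unsubstituted carbon of the pyrrole ring and as the terminus of the dienamine N7–C7a=C4a–C5=C6, C5 being blocked by the aryl ring. Precursor 7 arises in one pot from 6-aminouracil and a vanillin-derived nitrostyrene; hydrogenolysis of two benzyl ethers ends the synthesis.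

Key step: step 4

Remark: all pyrrolo[2,3-d]pyrimidinediones are written as the 1H,3H,7H-trilactam tautomer of the target; the target has no stereocenter, and intermediates 5 and 6 (one stereocenter each) are racemic.

Step 1
Reactants: 1 4-(benzyloxy)-3-methoxybenzaldehyde (O-benzylvanillin); 2 nitromethane
Product: 3 (E)-1-(benzyloxy)-2-methoxy-4-(2-nitrovinyl)benzene
Conditions: NH4OAc (cat.), AcOH, 100 °C
Reagents that add atoms: none
Why: Henry (nitroaldol) condensation followed by dehydration should give the conjugated nitroalkene, the E isomer being the thermodynamic product.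

Step 2
Reactants: 3 (E)-1-(benzyloxy)-2-methoxy-4-(2-nitrovinyl)benzene; 4 6-aminouracil
Product: 7 5-[4-(benzyloxy)-3-methoxyphenyl]-1H-pyrrolo[2,3-d]pyrimidine-2,4(3H,7H)-dione, via nitro Michael adduct 5 (not isolated), via aldehyde 6 (not isolated)
Conditions: H2O/EtOH, 70 °C; then aq NaOH, 0 °C → rt; then added to aq H2SO4, 0 °C → rt
Reagents that add atoms: none
Why: The enaminic C5 of 6-aminouracil should add to the benzylic carbon of the nitroalkene (Michael addition), the Nef reaction of the derived nitronate unveils an aldehyde, and condensation of this aldehyde with the neighbouring 6-amino group (5-exo-trig attack, then loss of water) closes and aromatises the pyrrole ring, which removes the racemic stereocenter of 5 and 6.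

Step 3
Reactants: 8 4-(benzyloxy)benzoyl chloride; 9 morpholine
Product: 10 [4-(benzyloxy)phenyl](morpholin-4-yl)methanone
Conditions: aq NaOH, CH2Cl2, 0 °C → rt
Reagents that add atoms: none
Why: Schotten–Baumann acylation of the secondary amine should give the tertiary amide needed for chloroiminium formation.

Step 4
Reactants: 7 5-[4-(benzyloxy)-3-methoxyphenyl]-1H-pyrrolo[2,3-d]pyrimidine-2,4(3H,7H)-dione; 10 [4-(benzyloxy)phenyl](morpholin-4-yl)methanone
Product: 13 6-[4-(benzyloxy)benzoyl]-5-[4-(benzyloxy)-3-methoxyphenyl]-1H-pyrrolo[2,3-d]pyrimidine-2,4(3H,7H)-dione, via chloroiminium salt 11 (not isolated), via C6 iminium salt 12 (not isolated)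
Conditions: 10, POCl3, 1,2-dichloroethane, 25 → 60 °C; then 7, MeCN, 80 °C; then aq NaOAc, 80 °C
Reagents that add atoms: water, O
Why: POCl3 should turn morpholide 10 into chloroiminium ion 11, whose iminium carbon is attacked by C6 of 7, and loss of HCl gives the conjugated iminium salt 12, which hot aqueous NaOAc hydrolyses to the ketone (electrophilic aromatic substitution by addition–elimination). The closest known reaction type is the Vilsmeier–Haack aroylation of pyrroles with tertiary benzamides and POCl3. No ring is closed and no stereocenter is formed. Site selectivity follows from the substitution pattern: C6 is the only C–H of the pyrrole ring and the terminus of the dienamine N7–C7a=C4a–C5=C6, which N1 also feeds, C5 is blocked by the aryl group, and attack of 11 at lactam N or O is reversible and is undone in the hydrolysis. Chemoselectivity over the benzyloxy(methoxy)phenyl ring is needed and should be secured by the weak electrophilicity of the chloroiminium ion, which reacts with enamine-type carbons but not with alkoxybenzenes, while the absence of a Lewis acid keeps both benzyl ethers and the methyl ether intact. A second aroylation is excluded because no further pyrrole C–H remains and the product is a deactivated vinylogous amide.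

Step 5
Reactants: 13 6-[4-(benzyloxy)benzoyl]-5-[4-(benzyloxy)-3-methoxyphenyl]-1H-pyrrolo[2,3-d]pyrimidine-2,4(3H,7H)-dione
Product: 14 Rigidin C
Conditions: H2 (1 atm), 10% Pd/C, DMF/MeOH, rt
Reagents that add atoms: none
Why: Hydrogenolysis of the two benzyl aryl ethers should free both phenols, while the methyl ether is inert and the diaryl ketone, a vinylogous amide conjugated with N7, resists reduction at 1 atm.

Compound list
1 | 4-(benzyloxy)-3-methoxybenzaldehyde (O-benzylvanillin) | COc1cc(C=O)ccc1OCc1ccccc1 | starting material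
2 | nitromethane | C[N+](=O)[O-] | starting material
3 | (E)-1-(benzyloxy)-2-methoxy-4-(2-nitrovinyl)benzene | COc1cc(/C=C/[N+](=O)[O-])ccc1OCc1ccccc1 | intermediate
4 | 6-aminouracil (6-aminopyrimidine-2,4(1H,3H)-dione) | Nc1cc(=O)[nH]c(=O)[nH]1 | starting material
5 | 6-amino-5-{1-[4-(benzyloxy)-3-methoxyphenyl]-2-nitroethyl}pyrimidine-2,4(1H,3H)-dione (racemic) | COc1cc(C(C[N+](=O)[O-])c2c(N)[nH]c(=O)[nH]c2=O)ccc1OCc1ccccc1 | intermediate
6 | 2-(6-amino-2,4-dioxo-1,2,3,4-tetrahydropyrimidin-5-yl)-2-[4-(benzyloxy)-3-methoxyphenyl]acetaldehyde (racemic) | COc1cc(C(C=O)c2c(N)[nH]c(=O)[nH]c2=O)ccc1OCc1ccccc1 | intermediate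
7 | 5-[4-(benzyloxy)-3-methoxyphenyl]-1H-pyrrolo[2,3-d]pyrimidine-2,4(3H,7H)-dione | COc1cc(-c2c[nH]c3[nH]c(=O)[nH]c(=O)c23)ccc1OCc1ccccc1 | intermediate
8 | 4-(benzyloxy)benzoyl chloride | O=C(Cl)c1ccc(OCc2ccccc2)cc1 | starting material
9 | morpholine | C1COCCN1 | starting material
10 | [4-(benzyloxy)phenyl](morpholin-4-yl)methanone | O=C(c1ccc(OCc2ccccc2)cc1)N1CCOCC1 | intermediate
11 | 4-{[4-(benzyloxy)phenyl]chloromethylidene}morpholin-4-ium dichlorophosphate | ClC(c1ccc(OCc2ccccc2)cc1)=[N+]1CCOCC1.[O-]P(=O)(Cl)Cl | intermediate
12 | 4-{[4-(benzyloxy)phenyl][5-(4-(benzyloxy)-3-methoxyphenyl)-2,4-dioxo-2,3,4,7-tetrahydro-1H-pyrrolo[2,3-d]pyrimidin-6-yl]methylidene}morpholin-4-ium chloride | COc1cc(-c2c(C(c3ccc(OCc4ccccc4)cc3)=[N+]3CCOCC3)[nH]c3[nH]c(=O)[nH]c(=O)c23)ccc1OCc1ccccc1.[Cl-] | intermediate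
13 | 6-[4-(benzyloxy)benzoyl]-5-[4-(benzyloxy)-3-methoxyphenyl]-1H-pyrrolo[2,3-d]pyrimidine-2,4(3H,7H)-dione | COc1cc(-c2c(C(=O)c3ccc(OCc4ccccc4)cc3)[nH]c3[nH]c(=O)[nH]c(=O)c23)ccc1OCc1ccccc1 | intermediate
14 | Rigidin C, 6-(4-hydroxybenzoyl)-5-(4-hydroxy-3-methoxyphenyl)-1H-pyrrolo[2,3-d]pyrimidine-2,4(3H,7H)-dione | COc1cc(-c2c(C(=O)c3ccc(O)cc3)[nH]c3[nH]c(=O)[nH]c(=O)c23)ccc1O | target

Total step count: 5. Longest linear sequence: 4 steps (steps 1, 2, 4 and 5); step 3 is a one-step side branch.

Steps most likely to fail

Step 4. The chloroiminium ion may be captured at the lactam oxygens faster than at C6, so that C-aroylation stalls or the pyrimidine ring undergoes chlorodehydroxylation. The fallback changes the bond-forming logic from electrophilic substitution to cross-coupling. It sets out from 7, which NIS in DMF at rt should iodinate at its only free pyrrole position to give 5-[4-(benzyloxy)-3-methoxyphenyl]-6-iodo-1H-pyrrolo[2,3-d]pyrimidine-2,4(3H,7H)-dione F1. A carbonylative Suzuki–Miyaura coupling of F1 with 4-(benzyloxy)phenylboronic acid (CO 1 atm, Pd(dppf)Cl2, K2CO3, anisole/DMF, 90 °C) then installs the aroyl group, and the route is rejoined at 13.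

Step 2. Retro-Michael fragmentation of the nitronate in base, or incomplete Nef hydrolysis with oxime or acid formation, may erode the one-pot annulation. The fallback replaces the Michael/Nef sequence by C-alkylation with an α-bromo aldehyde. It sets out from 1, which Wittig methoxymethylenation (MeOCH2PPh3Cl, KOtBu, THF, 0 °C) should convert into the enol ether 1-(benzyloxy)-2-methoxy-4-(2-methoxyvinyl)benzene F2 (E/Z mixture). NBS in MeCN/H2O at 0 °C turns F2 into the labile 2-[4-(benzyloxy)-3-methoxyphenyl]-2-bromoacetaldehyde F3 (racemic, used at once). Addition of 6-aminouracil 4 and NaOAc at 45 °C lets C5 of 4 displace the benzylic bromide; this gives aldehyde 6, which cyclises as in step 2, and the route is rejoined at 7.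

Step 5. Catalyst poisoning by the polar, poorly soluble heterocycle may leave the hydrogenolysis incomplete, or forcing conditions may start to reduce the diaryl ketone. The fallback replaces the reductive cleavage by acidolysis with a cation trap: it sets out from 13, which TFA with pentamethylbenzene at 25–50 °C should debenzylate at both ethers while the methyl ether survives, and it arrives directly at 14. No new compound is made on the way (F0).

Further compounds
F1 | step 4 | 5-[4-(benzyloxy)-3-methoxyphenyl]-6-iodo-1H-pyrrolo[2,3-d]pyrimidine-2,4(3H,7H)-dione | COc1cc(-c2c(I)[nH]c3[nH]c(=O)[nH]c(=O)c23)ccc1OCc1ccccc1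
F2 | step 2 | 1-(benzyloxy)-2-methoxy-4-(2-methoxyvinyl)benzene (E/Z mixture) | COC=Cc1ccc(OCc2ccccc2)c(OC)c1
F3 | step 2 | 2-[4-(benzyloxy)-3-methoxyphenyl]-2-bromoacetaldehyde (racemic) | COc1cc(C(Br)C=O)ccc1OCc1ccccc1
F0 | step 5 | none | none
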